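**Analysis of the target**

The target is a C–C linked biflavonoid without any stereocenter. One half is a 5-hydroxy-7-methoxyflavone; C3' of its ring B (a 4'-methoxyphenyl ring) is bonded to C6 of the other half, a 3,7-dihydroxy-4'-methoxyflavonol. The biaryl bond has one ortho oxygen on each side (OMe at C4' of the flavone, OH at C7 of the flavonol), so the axis rotates freely and raises no configurational question. Of the six peripheral oxygens three are methyl ethers and three are free hydroxyls, and each methyl group has to end up in its place without a late selective methylation. The 3-hydroxy-4-pyranone of the flavonol is prone to oxidation and both pyranone rings open in hot strong base, so the flavonol is best completed last. The difficulty is the bookkeeping of two different chromones on an ortho-oxygenated biaryl, and above all ring A of the flavone, whose two meta oxygens are differentiated (C5–OH peri to C4=O, C7–OMe, with C6–H and C8–H). That ring is a resorcinol monoether fused through C4a–C8a to a 4-pyranone. A vinylketene/alkoxyalkyne benzannulation gives exactly this pattern when the vinyl unit is the C2=C3 bond of a 4-pyranone that carries the ketene at C2, and the strategy rests on this. Ring A of the flavonol is an ordinary 4-substituted resorcinol and can come from a commercial arene.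

**Retrosynthetic reasoning**

Target 27 is opened at the flavonol ring C, at O1–C2 and at the C3–O bond, to chalcone 25. An Algar–Flynn–Oyamada oxidation forms both bonds in one operation, and it tolerates the free phenols, so the oxidation-sensitive 3-hydroxypyranone appears only in the last step. The forward reaction has to give the six-membered flavonol and not an aurone; the hydrogen at C6' of the chalcone ensures this.

Chalcone 25 is cut at its Cα=Cβ bond into methyl ketone 22 and aldehyde 23. This is the natural seam of a chalcone. It brings in the whole ring B of the flavonol as a commercial aldehyde, and the forward Claisen–Schmidt condensation only has to give the (E)-enone, which is the stable isomer.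

Ketone 22 is traced to its dibenzyl ether 21, and the acetyl group of 21 to the aryl bromide of 19 (cut at the aryl–acetyl C–C bond). The bromide is a placeholder. An acetyl group on the resorcinol ring would be a second enolizable methyl ketone in steps 4 to 6, whereas a C–Br bond is inert there and is exchanged for acetyl by a Stille coupling with an α-alkoxyvinyl tin reagent. Benzyl ethers are chosen because they survive base, acid and light and leave by hydrogenolysis without touching the three methyl ethers.

Flavone 19 is disconnected through ring A at C4a–C5, C5–C6, C7–C8 and C8–C8a into diazo ketone 12 and methoxyacetylene 15. Cutting here gives a ring A that arrives with OH at C5 and OMe at C7 already set, with no phloroglucinol to be methylated selectively. Ring C of the flavone is simply the 4-pyranone of 12. The forward reaction has to turn 12 into a pyranylketene, add 15 with the ynol-ether regiochemistry, and close the six-membered ring onto pyranone C3.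

Diazo ketone 12 is traced to methyl ketone 10 by a detrifluoroacetylative diazo transfer from a sulfonyl azide. Acylating a diazoalkane with a pyranone acid chloride is avoided: the C2=C3 bond of a 2-acyl-4-pyranone is flanked by two carbonyl groups and invites dipolar cycloaddition, and that route also needs an ester hydrolysis on a base-sensitive pyranone. Diazo transfer to the enolate-derived 1,3-dicarbonyl compound has neither problem.

Pyranone 10 is cut at the ring O–C bond and at the C–C bond next to the former ketal carbon, giving 1,3-diketone 6 and ester 7. Ester 7 carries the future acetyl group as a ketal, so only its ester end is electrophilic and it cannot enolize. The forward sequence is a terminal acylation of the dianion of 6, then acid cyclodehydration of the 1,3,5-triketone and ketal hydrolysis.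

Diketone 6 comes from methyl ketone 5 by a Claisen condensation with an acetate ester. Ketone 5 is cut at the biaryl bond into boronate 4 (from bromo ketone 3) and dibromide 2 (from 1). The two bromides of 2 are equivalent, so a single coupling needs no regiocontrol and leaves the second bromide as the placeholder described above. Methoxyacetylene 15 is made from chloroacetal 13 by double elimination.

**Alternatives that were turned down**

Alternative 1: Ring A of the flavonol is disconnected at C5–C6 and C4a–C8a.
- Forward key step: a Diels–Alder reaction of the oxygenated diene 4-(5-bromo-2-methoxyphenyl)-1-methoxy-1,3-bis(trimethylsilyloxy)buta-1,3-diene A1 with but-3-yn-2-one A2. Loss of the C1 alkoxy group and desilylation aromatize the adduct to 1-[5-(5-bromo-2-methoxyphenyl)-2,4-dihydroxyphenyl]ethanone A3.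
- For it: the diene and the ynone are strongly and oppositely polarized, so the regiochemistry is dependable. The reaction is thermal and belongs to a well-used class. A3 is the chalcone precursor with free hydroxyls, so no placeholder bromide, no tin reagent and no benzyl group are needed on that ring.
- Against it: it constructs the easier ring. The 2,4-dihydroxyacetophenone pattern is what commercial resorcinols already supply, so the ring synthesis gains little. The diene terminus that must form C5–C6 carries an ortho-substituted aryl group, which slows the cycloaddition, and A1 is a moisture-sensitive silyl ketene acetal. The flavone half with its 5-OH/7-OMe pattern would still have to be built from the bromide of A3 by classical acylation chemistry on a selectively methylated phloroglucinol ketone, in a molecule that already holds one methyl ketone.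
- Comparison: on precedent and on the absence of photochemistry it is stronger than the chosen route. The chosen route instead creates the differentiated ring A in one step and keeps a single methyl ketone in play at any time.

Alternative 2: Ring C of the flavone is disconnected at C2=C3, with O1–C2 traced to an aryl ester.
- Forward key step: the acylphosphorane 3-(benzyloxy)-5-methoxy-2-[(triphenylphosphoranylidene)acetyl]phenyl 3-[3,7-bis(benzyloxy)-2-(4-methoxyphenyl)-4-oxo-4H-chromen-6-yl]-4-methoxybenzoate A4 is heated. The ylide carbon attacks the ester carbonyl, the phosphine oxide leaves, and the 3,7,5-tri-O-benzyl derivative A5 results, one hydrogenolysis from the target.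
- For it: it is the most convergent plan, it runs under neutral conditions, the intramolecular ester olefination is established for flavones, and A5 is a late intermediate.
- Against it: the complete flavonol–biaryl acid must be made first, with O3 and O7 protected, which puts a long linear sequence on the valuable fragment. The phosphorane half needs a phloroglucinol ketone with three different oxygens (free OH, OBn, OMe), so the ring A pattern is paid for in protecting-group steps. Acylation of the phenol next to the ylide competes with acylation at the ylide carbon. An ester carbonyl is a reluctant Wittig acceptor and needs high temperature.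
- Comparison: on convergence and precedent it is stronger. The chosen route offers a ring A whose oxygen pattern comes from bond formation and not from protecting-group sorting, and fewer operations overall.

Alternative 3: Ring A of the flavone is disconnected at C4a–C8a into a linear poly-β-carbonyl chain.
- Forward key step: methyl 9-{3-[3,7-bis(benzyloxy)-2-(4-methoxyphenyl)-4-oxo-4H-chromen-6-yl]-4-methoxyphenyl}-3,5,7,9-tetraoxononanoate A6, under a magnesium alkoxide base, undergoes intramolecular Claisen attack of the C6 carbanion on the ester carbon. This gives the acylphloroglucinol 1-{3-[3,7-bis(benzyloxy)-2-(4-methoxyphenyl)-4-oxo-4H-chromen-6-yl]-4-methoxyphenyl}-3-(2,4,6-trihydroxyphenyl)propane-1,3-dione A7. Cyclodehydration, methylation of O7 and debenzylation would follow.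
- For it: the folding is biomimetic, all ring A carbons come from one acetate-type chain, and the Claisen mode is known for simple aryl groups.
- Against it: the same chain can fold by aldol attack of C2 on the C7 carbonyl or close to pyranones, so the mode of cyclization is not secured by the structure. A6 has to be assembled by polyanion acylation with the advanced, base-sensitive flavonol fragment. A7 carries undifferentiated phenols, so a selective O7 methylation is still needed after ring C is closed.
- Comparison: it shares the idea of building ring A but is equal at best on step count and weaker on control. The chosen benzannulation fixes the regiochemistry through ketene polarization and brings the methyl ether in with the alkyne. Alternative 3 is stronger only in using no light and no diazo compound.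

Key step: step 8

Remarks on the chemistry:
- Methoxyacetylene 15 is assumed not to be a stock item; it is prepared in step 7 and used as a freshly distilled cold solution.
- Ar stands for the 3-[2,4-bis(benzyloxy)-5-bromophenyl]-4-methoxyphenyl group.
- Partly converted species of the two twofold reactions (monobenzyl ether in step 1, monodebenzylated ketones in step 10) are not numbered.

**Route**

Step 1
Reactants: 1 4,6-dibromoresorcinol
Product: 2 1,5-bis(benzyloxy)-2,4-dibromobenzene
Conditions: BnBr (2.3 equiv), K2CO3, DMF, 60 °C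
Reagents that add atoms: benzyl bromide, BrCc1ccccc1
Why: Williamson etherification of both phenols; the aryl C–Br bonds are inert to carbonate, and the symmetric product has two equivalent bromides for step 3.

Step 2
Reactants: 3 1-(3-bromo-4-methoxyphenyl)ethanone
Product: 4 1-[4-methoxy-3-(4,4,5,5-tetramethyl-1,3,2-dioxaborolan-2-yl)phenyl]ethanone
Conditions: B2pin2 (1.2 equiv), PdCl2(dppf) (3 mol %), KOAc, 1,4-dioxane, 90 °C
Reagents that add atoms: bis(pinacolato)diboron, CC1(C)OB(OC1(C)C)B1OC(C)(C)C(C)(C)O1
Why: Miyaura borylation; the weak base KOAc leaves the methyl ketone unenolized and suppresses biaryl homocoupling.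

Step 3
Reactants: 4 1-[4-methoxy-3-(4,4,5,5-tetramethyl-1,3,2-dioxaborolan-2-yl)phenyl]ethanone; 2 1,5-bis(benzyloxy)-2,4-dibromobenzene
Product: 5 1-{3-[2,4-bis(benzyloxy)-5-bromophenyl]-4-methoxyphenyl}ethanone (Ar–COCH3)
Conditions: 2 (3 equiv), Pd(PPh3)4 (5 mol %), K2CO3, toluene/EtOH/H2O, 85 °C; unreacted 2 recovered
Reagents that add atoms: none
Why: Suzuki–Miyaura coupling; with the dibromide in threefold excess the boronate should be consumed mainly by single coupling, and since the two bromides of 2 are equivalent there is no regiochemical issue.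

Step 4
Reactants: 5 1-{3-[2,4-bis(benzyloxy)-5-bromophenyl]-4-methoxyphenyl}ethanone
Product: 6 1-Ar-butane-1,3-dione
Conditions: NaH (2.5 equiv), EtOAc (5 equiv), THF, 0 °C to reflux; then aq. HCl
Reagents that add atoms: ethyl acetate, CCOC(C)=O
Why: Crossed Claisen condensation of the ketone enolate with the ester in excess; the product leaves the equilibrium as its stabilized diketonate.

Step 5
Reactants: 6 1-Ar-butane-1,3-dione; 7 methyl 2,2-dimethoxypropanoate
Product: 10 2-acetyl-6-Ar-4H-pyran-4-one, via triketone ketal 8 (not isolated), via pyranone ketal 9 (not isolated)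
Conditions: LiN(i-Pr)2 (3.1 equiv), THF, −78 to −20 °C; 7 (1.5 equiv), −78 °C to rt; then HCl (4 M in dioxane, excess), rt; then H2O, 50 °C
Reagents that add atoms: water, O
Why: The dianion of the 1,3-diketone is acylated at its terminal carbon, the more basic site, by the non-enolizable α,α-dialkoxy ester (Claisen condensation; the third equivalent of base keeps the product deprotonated). Acid then cyclodehydrates the 1,3,5-triketone to the 4-pyranone and hydrolyses the ketal to the acetyl group.

Step 6
Reactants: 10 2-acetyl-6-Ar-4H-pyran-4-one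
Product: 12 2-diazo-1-(6-Ar-4-oxo-4H-pyran-2-yl)ethanone, via trifluoroacetyl diketone 11 (not isolated)
Conditions: LiN(SiMe3)2 (1.1 equiv), THF, −78 °C; CF3CO2CH2CF3 (1.2 equiv); 5 % aq. HCl wash; crude 11, MeSO2N3 (1.5 equiv), Et3N, H2O, MeCN, rt
Reagents that add atoms: methanesulfonyl azide, CS(=O)(=O)N=[N+]=[N-] (2,2,2-trifluoroethyl trifluoroacetate, O=C(OCC(F)(F)F)C(F)(F)F, supplies only the trifluoroacetyl group of 11, which is lost again)
Why: Detrifluoroacetylative diazo transfer: the lithium enolate of the methyl ketone is trifluoroacetylated, and the activated 1,3-dicarbonyl compound takes the diazo group from the sulfonyl azide with loss of the trifluoroacetyl group. No diazoalkane is present that could add to the pyranone C2=C3 bond.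

Step 7
Reactants: 13 2-chloro-1,1-dimethoxyethane
Product: 15 methoxyethyne (methoxyacetylene), via sodium methoxyethynide 14 (not isolated)
Conditions: NaNH2 (3.2 equiv), NH3(l), −33 °C; evaporate NH3; cold sat. aq. NaCl; distil into a −78 °C trap
Reagents that add atoms: none
Why: Two successive β-eliminations (hydrogen chloride, then methanol) from the chloroacetal give the ynol ether, held as its sodium acetylide until the aqueous quench; this is the standard access to 1-alkoxyalkynes.

Step 8
Reactants: 12 2-diazo-1-(6-Ar-4-oxo-4H-pyran-2-yl)ethanone; 15 methoxyethyne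
Product: 19 2-Ar-5-hydroxy-7-methoxy-4H-chromen-4-one, via pyranylketene 16 (not isolated), via methoxycyclobutenone 17 (not isolated), via dienylketene 18 (not isolated)
Conditions: 15 (5 equiv), dry degassed ClCH2CH2Cl, hν (365 nm, Pyrex), 15–20 °C, sealed vessel; then 80 °C, sealed
Reagents that add atoms: none
Why: Proposed new method: light should expel nitrogen from 12 while the pyranyl group shifts from the acyl carbon to the former diazo carbon (Wolff rearrangement, forming C8–C8a) to give ketene 16; the closest known reaction type is the Danheiser benzannulation of aryl and heteroaryl diazomethyl ketones with alkoxy- and silyloxyalkynes, for which a 4-pyranon-2-yl ketone is an untried substrate class. Ketene 16 should add 15 in a (2+2) cycloaddition in which the nucleophilic CH terminus of the ynol ether bonds to the ketene carbonyl carbon (C5–C6) and the oxygen-bearing carbon to the ketene α-carbon (C7–C8), giving cyclobutenone 17. Four-electron electrocyclic opening of 17 (cleavage of the bond between the carbonyl carbon and the pyranyl-bearing carbon) gives dienylketene 18, and ring A is closed by a six-electron electrocyclization in which the ketene carbon bonds to pyranone C3 (C4a–C5); tautomerization of the cyclohexadienone restores the pyranone and gives the phenol. No stereocenter is created: the sp3 carbon of 17 is racemic and disappears on ring opening. The step needs one regiochemical outcome, OH at C5 and OMe at C7, and the opposed polarization of ketene and ynol ether in the (2+2) step secures it. The site of closure is not in question, because within the pyranone the ketene-bearing carbon has only C3 and the ring oxygen as neighbours. The geometric isomer of 18 that cannot reach C3 should re-close to 17 and open again, so that both funnel to 19. The closing carbon C3 is the nucleophilic β-carbon of the pyranone enol ether and matches the electrophilic ketene carbon, 365 nm light is absorbed by the diazo ketone and not by the aryl bromide, and the peri hydrogen bond of 19 keeps the new phenol from trapping 16.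

Step 9
Reactants: 19 2-Ar-5-hydroxy-7-methoxy-4H-chromen-4-one
Product: 21 2-{3-[5-acetyl-2,4-bis(benzyloxy)phenyl]-4-methoxyphenyl}-5-hydroxy-7-methoxy-4H-chromen-4-one, via ethoxyvinyl ether 20 (not isolated)
Conditions: Bu3SnC(OEt)=CH2 (1.5 equiv), Pd(PPh3)4 (5 mol %), toluene, 105 °C; then 1 M HCl, THF, rt; aq. KF wash
Reagents that add atoms: tributyl(1-ethoxyvinyl)stannane, CCOC(=C)[Sn](CCCC)(CCCC)CCCC; water, O
Why: Stille coupling of the aryl bromide with an acetyl-anion equivalent; the neutral conditions tolerate the chelated 5-OH and the pyranone, and mild acid hydrolyses the enol ether to the methyl ketone without touching the benzyl ethers.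

Step 10
Reactants: 21 2-{3-[5-acetyl-2,4-bis(benzyloxy)phenyl]-4-methoxyphenyl}-5-hydroxy-7-methoxy-4H-chromen-4-one
Product: 22 2-[3-(5-acetyl-2,4-dihydroxyphenyl)-4-methoxyphenyl]-5-hydroxy-7-methoxy-4H-chromen-4-one
Conditions: H2 (1 atm), Pd/C (10 wt %), THF/MeOH, rt
Reagents that add atoms: none
Why: Hydrogenolysis of the two benzyl aryl ethers; methyl ethers, the aryl ketone and the flavone C2=C3 bond should stay intact at one atmosphere, and the bromide that hydrogen would have removed has already been used.

Step 11
Reactants: 22 2-[3-(5-acetyl-2,4-dihydroxyphenyl)-4-methoxyphenyl]-5-hydroxy-7-methoxy-4H-chromen-4-one; 23 4-methoxybenzaldehyde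
Product: 25 2-{3-[2,4-dihydroxy-5-[(2E)-3-(4-methoxyphenyl)prop-2-enoyl]phenyl]-4-methoxyphenyl}-5-hydroxy-7-methoxy-4H-chromen-4-one, via aldol adduct 24 (not isolated)
Conditions: 23 (1.5 equiv), KOH (50 % aq.), EtOH, rt; then aq. HCl
Reagents that add atoms: none
Why: Claisen–Schmidt condensation (aldol addition, then E1cB loss of water) with a non-enolizable aldehyde gives the thermodynamic (E)-enone; 2',4'-dihydroxyacetophenones are known to condense as their phenoxides in concentrated alkali at room temperature.

Step 12
Reactants: 25 2-{3-[2,4-dihydroxy-5-[(2E)-3-(4-methoxyphenyl)prop-2-enoyl]phenyl]-4-methoxyphenyl}-5-hydroxy-7-methoxy-4H-chromen-4-one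
Product: 27 target, via trans-dihydroflavonol 26 (not isolated)
Conditions: H2O2 (30 % aq.), NaOH (aq.), MeOH, 0 °C to rt; then aq. HCl
Reagents that add atoms: hydrogen peroxide, OO
Why: Algar–Flynn–Oyamada oxidation: the 2'-phenoxide adds to the enone β-carbon while the α-carbon is hydroxylated by peroxide, and the resulting trans-dihydroflavonol is dehydrogenated by the same alkaline peroxide to the flavonol, its two transient stereocenters disappearing. The hydrogen at C6' of the chalcone is the condition under which the flavonol and not an aurone is formed.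

**Compound list**

1 | 4,6-dibromoresorcinol (4,6-dibromobenzene-1,3-diol) | Oc1cc(O)c(Br)cc1Br | starting material
2 | 1,5-bis(benzyloxy)-2,4-dibromobenzene | Brc1cc(Br)c(OCc2ccccc2)cc1OCc1ccccc1 | intermediate
3 | 1-(3-bromo-4-methoxyphenyl)ethanone | CC(=O)c1ccc(OC)c(Br)c1 | starting material
4 | 1-[4-methoxy-3-(4,4,5,5-tetramethyl-1,3,2-dioxaborolan-2-yl)phenyl]ethanone | CC(=O)c1ccc(OC)c(B2OC(C)(C)C(C)(C)O2)c1 | intermediate
5 | 1-{3-[2,4-bis(benzyloxy)-5-bromophenyl]-4-methoxyphenyl}ethanone | CC(=O)c1ccc(OC)c(-c2cc(Br)c(OCc3ccccc3)cc2OCc2ccccc2)c1 | intermediate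
6 | 1-{3-[2,4-bis(benzyloxy)-5-bromophenyl]-4-methoxyphenyl}butane-1,3-dione | CC(=O)CC(=O)c1ccc(OC)c(-c2cc(Br)c(OCc3ccccc3)cc2OCc2ccccc2)c1 | intermediate
7 | methyl 2,2-dimethoxypropanoate | COC(=O)C(C)(OC)OC | starting material
8 | 1-{3-[2,4-bis(benzyloxy)-5-bromophenyl]-4-methoxyphenyl}-6,6-dimethoxyheptane-1,3,5-trione (not isolated) | CC(OC)(OC)C(=O)CC(=O)CC(=O)c1ccc(OC)c(-c2cc(Br)c(OCc3ccccc3)cc2OCc2ccccc2)c1 | intermediate
9 | 2-{3-[2,4-bis(benzyloxy)-5-bromophenyl]-4-methoxyphenyl}-6-(1,1-dimethoxyethyl)-4H-pyran-4-one (not isolated) | CC(OC)(OC)c1cc(=O)cc(-c2ccc(OC)c(-c3cc(Br)c(OCc4ccccc4)cc3OCc3ccccc3)c2)o1 | intermediate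
10 | 2-acetyl-6-{3-[2,4-bis(benzyloxy)-5-bromophenyl]-4-methoxyphenyl}-4H-pyran-4-one | CC(=O)c1cc(=O)cc(-c2ccc(OC)c(-c3cc(Br)c(OCc4ccccc4)cc3OCc3ccccc3)c2)o1 | intermediate
11 | 1-(6-{3-[2,4-bis(benzyloxy)-5-bromophenyl]-4-methoxyphenyl}-4-oxo-4H-pyran-2-yl)-4,4,4-trifluorobutane-1,3-dione (not isolated) | O=C(CC(=O)C(F)(F)F)c1cc(=O)cc(-c2ccc(OC)c(-c3cc(Br)c(OCc4ccccc4)cc3OCc3ccccc3)c2)o1 | intermediate
12 | 2-diazo-1-(6-{3-[2,4-bis(benzyloxy)-5-bromophenyl]-4-methoxyphenyl}-4-oxo-4H-pyran-2-yl)ethanone | [N-]=[N+]=CC(=O)c1cc(=O)cc(-c2ccc(OC)c(-c3cc(Br)c(OCc4ccccc4)cc3OCc3ccccc3)c2)o1 | intermediate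
13 | 2-chloro-1,1-dimethoxyethane (chloroacetaldehyde dimethyl acetal) | COC(CCl)OC | starting material
14 | sodium methoxyethynide (not isolated) | COC#[C-].[Na+] | intermediate
15 | methoxyethyne (methoxyacetylene) | COC#C | intermediate
16 | 2-(6-{3-[2,4-bis(benzyloxy)-5-bromophenyl]-4-methoxyphenyl}-4-oxo-4H-pyran-2-yl)ethen-1-one (ketene, not isolated) | O=C=Cc1cc(=O)cc(-c2ccc(OC)c(-c3cc(Br)c(OCc4ccccc4)cc3OCc3ccccc3)c2)o1 | intermediate
17 | 4-(6-{3-[2,4-bis(benzyloxy)-5-bromophenyl]-4-methoxyphenyl}-4-oxo-4H-pyran-2-yl)-3-methoxycyclobut-2-en-1-one (racemic, not isolated) | COC1=CC(=O)C1c1cc(=O)cc(-c2ccc(OC)c(-c3cc(Br)c(OCc4ccccc4)cc3OCc3ccccc3)c2)o1 | intermediate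
18 | (3E)-4-(6-{3-[2,4-bis(benzyloxy)-5-bromophenyl]-4-methoxyphenyl}-4-oxo-4H-pyran-2-yl)-3-methoxybuta-1,3-dien-1-one (not isolated) | O=C=C/C(OC)=C\c1cc(=O)cc(-c2ccc(OC)c(-c3cc(Br)c(OCc4ccccc4)cc3OCc3ccccc3)c2)o1 | intermediate
19 | 2-{3-[2,4-bis(benzyloxy)-5-bromophenyl]-4-methoxyphenyl}-5-hydroxy-7-methoxy-4H-chromen-4-one | COc1cc(O)c2c(=O)cc(-c3ccc(OC)c(-c4cc(Br)c(OCc5ccccc5)cc4OCc4ccccc4)c3)oc2c1 | intermediate
20 | 2-{3-[2,4-bis(benzyloxy)-5-(1-ethoxyethenyl)phenyl]-4-methoxyphenyl}-5-hydroxy-7-methoxy-4H-chromen-4-one (not isolated) | CCOC(=C)c1cc(-c2cc(-c3cc(=O)c4c(O)cc(OC)cc4o3)ccc2OC)c(OCc2ccccc2)cc1OCc1ccccc1 | intermediate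
21 | 2-{3-[5-acetyl-2,4-bis(benzyloxy)phenyl]-4-methoxyphenyl}-5-hydroxy-7-methoxy-4H-chromen-4-one | CC(=O)c1cc(-c2cc(-c3cc(=O)c4c(O)cc(OC)cc4o3)ccc2OC)c(OCc2ccccc2)cc1OCc1ccccc1 | intermediate
22 | 2-[3-(5-acetyl-2,4-dihydroxyphenyl)-4-methoxyphenyl]-5-hydroxy-7-methoxy-4H-chromen-4-one | CC(=O)c1cc(-c2cc(-c3cc(=O)c4c(O)cc(OC)cc4o3)ccc2OC)c(O)cc1O | intermediate
23 | 4-methoxybenzaldehyde | COc1ccc(C=O)cc1 | starting material
24 | 2-{3-[2,4-dihydroxy-5-[3-hydroxy-3-(4-methoxyphenyl)propanoyl]phenyl]-4-methoxyphenyl}-5-hydroxy-7-methoxy-4H-chromen-4-one (racemic, not isolated) | COc1ccc(C(O)CC(=O)c2cc(-c3cc(-c4cc(=O)c5c(O)cc(OC)cc5o4)ccc3OC)c(O)cc2O)cc1 | intermediate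
25 | 2-{3-[2,4-dihydroxy-5-[(2E)-3-(4-methoxyphenyl)prop-2-enoyl]phenyl]-4-methoxyphenyl}-5-hydroxy-7-methoxy-4H-chromen-4-one | COc1ccc(/C=C/C(=O)c2cc(-c3cc(-c4cc(=O)c5c(O)cc(OC)cc5o4)ccc3OC)c(O)cc2O)cc1 | intermediate
26 | rac-(2R,3R)-3,7-dihydroxy-6-[5-(5-hydroxy-7-methoxy-4-oxo-4H-chromen-2-yl)-2-methoxyphenyl]-2-(4-methoxyphenyl)-2,3-dihydro-4H-chromen-4-one (trans, one enantiomer drawn, not isolated) | COc1ccc([C@@H]2[C@H](C(=O)c3cc(-c4cc(-c5cc(=O)c6c(O)cc(OC)cc6o5)ccc4OC)c(O)cc3O2)O)cc1 | intermediate
27 | 3,7-dihydroxy-6-[5-(5-hydroxy-7-methoxy-4-oxo-4H-chromen-2-yl)-2-methoxyphenyl]-2-(4-methoxyphenyl)-4H-chromen-4-one | COc1ccc(-c2oc3cc(O)c(-c4cc(-c5cc(=O)c6c(O)cc(OC)cc6o5)ccc4OC)cc3c(=O)c2O)cc1 | target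

**Step count and risk**

Total step count: 12. Longest linear sequence: 10 steps (3 → 4 → 5 → 6 → 10 → 12 → 19 → 21 → 22 → 25 → 27; the branch from 1 is equally long).

Least certain steps:

Step 8 (key step). Several processes can divert it.
- The 6-aryl-4-pyranone chromophore may absorb in competition with the diazo ketone and undergo its own photoisomerization.
- The ketene may be intercepted by traces of moisture before it meets the volatile, polymerization-prone ynol ether.
- The electrocyclization onto the pyranone may stall at the cyclobutenone, because closure costs the pyranone its conjugation transiently.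
- Photolytic loss of bromine is possible at shorter wavelengths.

Fallback with known chemistry, from 2 to 19:
- Dibromide 2 (in excess) is coupled under the conditions of step 3 with commercial [2-methoxy-5-(methoxycarbonyl)phenyl]boronic acid to give methyl 3-[2,4-bis(benzyloxy)-5-bromophenyl]-4-methoxybenzoate F1.
- Saponification (LiOH, THF/H2O) gives 3-[2,4-bis(benzyloxy)-5-bromophenyl]-4-methoxybenzoic acid F2, and oxalyl chloride with catalytic DMF gives 3-[2,4-bis(benzyloxy)-5-bromophenyl]-4-methoxybenzoyl chloride F3.
- Commercial 1-(2,6-dihydroxy-4-methoxyphenyl)ethanone, lithiated with excess LiN(SiMe3)2 in THF at −78 °C, is aroylated at carbon by F3 to 1-{3-[2,4-bis(benzyloxy)-5-bromophenyl]-4-methoxyphenyl}-3-(2,6-dihydroxy-4-methoxyphenyl)propane-1,3-dione F4.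
- Cyclodehydration (AcOH, catalytic H2SO4, 60 °C) closes ring C through either of the two equivalent hydroxyls and returns to the route at 19.

Step 5. Three things can go wrong.
- Acylation at the α-quaternary ketal ester may be slow, so that proton transfer quenches the dianion.
- The polyanionic chain may close by aldol condensation to a benzenoid by-product.
- Ketal hydrolysis may run ahead of pyranone formation and open a path to a furanone.

Fallback, from 6 to 12 (it also bypasses step 6):
- The dianion of 6 is condensed with diethyl oxalate to ethyl 6-{3-[2,4-bis(benzyloxy)-5-bromophenyl]-4-methoxyphenyl}-2,4,6-trioxohexanoate F5.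
- Acid (AcOH, HCl) cyclizes F5 to ethyl 6-{3-[2,4-bis(benzyloxy)-5-bromophenyl]-4-methoxyphenyl}-4-oxo-4H-pyran-2-carboxylate F6.
- Hydrolysis with LiOH at 0 °C gives 6-{3-[2,4-bis(benzyloxy)-5-bromophenyl]-4-methoxyphenyl}-4-oxo-4H-pyran-2-carboxylic acid F7, and oxalyl chloride gives 6-{3-[2,4-bis(benzyloxy)-5-bromophenyl]-4-methoxyphenyl}-4-oxo-4H-pyran-2-carbonyl chloride F8.
- Adding F8 to excess diazomethane in ether at −10 °C gives 12.
- This path is kept in reserve because the diazoalkane may also add across the activated pyranone double bond.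

Step 3. Twofold coupling of the symmetric dibromide and protodeboronation of the ortho-methoxy boronate may erode the single-coupling product and complicate its separation from recovered 2.

Fallback, from 4 to 5:
- Commercial 4-bromoresorcinol is dibenzylated to 2,4-bis(benzyloxy)-1-bromobenzene F9.
- Suzuki coupling of F9 with 4 gives 1-{3-[2,4-bis(benzyloxy)phenyl]-4-methoxyphenyl}ethanone F10.
- N-bromosuccinimide in MeCN at 0 °C then brominates the resorcinol ring para to one benzyloxy group and ortho to the other, giving 5. The site between the two ethers is shielded and the acetylated anisole ring is deactivated.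

Step 11 (and with it step 12). The para-phenoxide of the triply deprotonated ketone suppresses enolization, so the condensation may be slow, and prolonged concentrated alkali may open the flavone ring by conjugate attack of hydroxide. In step 12 the free phenoxides may be over-oxidized by peroxide.

Fallback, from 21 to 27:
- MgBr2·OEt2 in toluene/Et2O at reflux removes, by chelation, only the benzyl group ortho to the acetyl carbonyl. This gives 2-{3-[5-acetyl-2-(benzyloxy)-4-hydroxyphenyl]-4-methoxyphenyl}-5-hydroxy-7-methoxy-4H-chromen-4-one F11.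
- The Claisen–Schmidt condensation with 23 then runs in dilute KOH/EtOH to 2-{3-[2-(benzyloxy)-4-hydroxy-5-[(2E)-3-(4-methoxyphenyl)prop-2-enoyl]phenyl]-4-methoxyphenyl}-5-hydroxy-7-methoxy-4H-chromen-4-one F12.
- Algar–Flynn–Oyamada oxidation gives 7-(benzyloxy)-3-hydroxy-6-[5-(5-hydroxy-7-methoxy-4-oxo-4H-chromen-2-yl)-2-methoxyphenyl]-2-(4-methoxyphenyl)-4H-chromen-4-one F13.
- Hydrogenolysis (H2, Pd/C, THF/MeOH) gives 27.

**Further compounds**

F1 | step 8 | methyl 3-[2,4-bis(benzyloxy)-5-bromophenyl]-4-methoxybenzoate | COC(=O)c1ccc(OC)c(-c2cc(Br)c(OCc3ccccc3)cc2OCc2ccccc2)c1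
F2 | step 8 | 3-[2,4-bis(benzyloxy)-5-bromophenyl]-4-methoxybenzoic acid | OC(=O)c1ccc(OC)c(-c2cc(Br)c(OCc3ccccc3)cc2OCc2ccccc2)c1
F3 | step 8 | 3-[2,4-bis(benzyloxy)-5-bromophenyl]-4-methoxybenzoyl chloride | O=C(Cl)c1ccc(OC)c(-c2cc(Br)c(OCc3ccccc3)cc2OCc2ccccc2)c1
F4 | step 8 | 1-{3-[2,4-bis(benzyloxy)-5-bromophenyl]-4-methoxyphenyl}-3-(2,6-dihydroxy-4-methoxyphenyl)propane-1,3-dione | COc1cc(O)c(C(=O)CC(=O)c2ccc(OC)c(-c3cc(Br)c(OCc4ccccc4)cc3OCc3ccccc3)c2)c(O)c1
F5 | step 5 | ethyl 6-{3-[2,4-bis(benzyloxy)-5-bromophenyl]-4-methoxyphenyl}-2,4,6-trioxohexanoate | CCOC(=O)C(=O)CC(=O)CC(=O)c1ccc(OC)c(-c2cc(Br)c(OCc3ccccc3)cc2OCc2ccccc2)c1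
F6 | step 5 | ethyl 6-{3-[2,4-bis(benzyloxy)-5-bromophenyl]-4-methoxyphenyl}-4-oxo-4H-pyran-2-carboxylate | CCOC(=O)c1cc(=O)cc(-c2ccc(OC)c(-c3cc(Br)c(OCc4ccccc4)cc3OCc3ccccc3)c2)o1
F7 | step 5 | 6-{3-[2,4-bis(benzyloxy)-5-bromophenyl]-4-methoxyphenyl}-4-oxo-4H-pyran-2-carboxylic acid | OC(=O)c1cc(=O)cc(-c2ccc(OC)c(-c3cc(Br)c(OCc4ccccc4)cc3OCc3ccccc3)c2)o1
F8 | step 5 | 6-{3-[2,4-bis(benzyloxy)-5-bromophenyl]-4-methoxyphenyl}-4-oxo-4H-pyran-2-carbonyl chloride | O=C(Cl)c1cc(=O)cc(-c2ccc(OC)c(-c3cc(Br)c(OCc4ccccc4)cc3OCc3ccccc3)c2)o1
F9 | step 3 | 2,4-bis(benzyloxy)-1-bromobenzene | Brc1ccc(OCc2ccccc2)cc1OCc1ccccc1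
F10 | step 3 | 1-{3-[2,4-bis(benzyloxy)phenyl]-4-methoxyphenyl}ethanone | CC(=O)c1ccc(OC)c(-c2ccc(OCc3ccccc3)cc2OCc2ccccc2)c1
F11 | step 11 | 2-{3-[5-acetyl-2-(benzyloxy)-4-hydroxyphenyl]-4-methoxyphenyl}-5-hydroxy-7-methoxy-4H-chromen-4-one | CC(=O)c1cc(-c2cc(-c3cc(=O)c4c(O)cc(OC)cc4o3)ccc2OC)c(OCc2ccccc2)cc1O
F12 | step 11 | 2-{3-[2-(benzyloxy)-4-hydroxy-5-[(2E)-3-(4-methoxyphenyl)prop-2-enoyl]phenyl]-4-methoxyphenyl}-5-hydroxy-7-methoxy-4H-chromen-4-one | COc1ccc(/C=C/C(=O)c2cc(-c3cc(-c4cc(=O)c5c(O)cc(OC)cc5o4)ccc3OC)c(OCc3ccccc3)cc2O)cc1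
F13 | step 11 | 7-(benzyloxy)-3-hydroxy-6-[5-(5-hydroxy-7-methoxy-4-oxo-4H-chromen-2-yl)-2-methoxyphenyl]-2-(4-methoxyphenyl)-4H-chromen-4-one | COc1ccc(-c2oc3cc(OCc4ccccc4)c(-c4cc(-c5cc(=O)c6c(O)cc(OC)cc6o5)ccc4OC)cc3c(=O)c2O)cc1
A1 | alternative 1 | 4-(5-bromo-2-methoxyphenyl)-1-methoxy-1,3-bis(trimethylsilyloxy)buta-1,3-diene (double-bond geometry not specified) | COC(O[Si](C)(C)C)=CC(O[Si](C)(C)C)=Cc1cc(Br)ccc1OC
A2 | alternative 1 | but-3-yn-2-one | CC(=O)C#C
A3 | alternative 1 | 1-[5-(5-bromo-2-methoxyphenyl)-2,4-dihydroxyphenyl]ethanone | CC(=O)c1cc(-c2cc(Br)ccc2OC)c(O)cc1O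
A4 | alternative 2 | 3-(benzyloxy)-5-methoxy-2-[(triphenylphosphoranylidene)acetyl]phenyl 3-[3,7-bis(benzyloxy)-2-(4-methoxyphenyl)-4-oxo-4H-chromen-6-yl]-4-methoxybenzoate | O=C(C=P(c1ccccc1)(c1ccccc1)c1ccccc1)c1c(OCc2ccccc2)cc(OC)cc1OC(=O)c1ccc(OC)c(-c2cc3c(=O)c(OCc4ccccc4)c(-c4ccc(OC)cc4)oc3cc2OCc2ccccc2)c1
A5 | alternative 2 | 3,7,5-tri-O-benzyl derivative of the target (benzyl on flavonol O3 and O7 and on flavone O5) | COc1ccc(-c2oc3cc(OCc4ccccc4)c(-c4cc(-c5cc(=O)c6c(OCc7ccccc7)cc(OC)cc6o5)ccc4OC)cc3c(=O)c2OCc2ccccc2)cc1
A6 | alternative 3 | methyl 9-{3-[3,7-bis(benzyloxy)-2-(4-methoxyphenyl)-4-oxo-4H-chromen-6-yl]-4-methoxyphenyl}-3,5,7,9-tetraoxononanoate | COC(=O)CC(=O)CC(=O)CC(=O)CC(=O)c1ccc(OC)c(-c2cc3c(=O)c(OCc4ccccc4)c(-c4ccc(OC)cc4)oc3cc2OCc2ccccc2)c1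
A7 | alternative 3 | 1-{3-[3,7-bis(benzyloxy)-2-(4-methoxyphenyl)-4-oxo-4H-chromen-6-yl]-4-methoxyphenyl}-3-(2,4,6-trihydroxyphenyl)propane-1,3-dione | O=C(CC(=O)c1ccc(OC)c(-c2cc3c(=O)c(OCc4ccccc4)c(-c4ccc(OC)cc4)oc3cc2OCc2ccccc2)c1)c1c(O)cc(O)cc1O
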